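(The numbers in the tables were computed with constants of no real substance.)

A small charge of solid reagent went into the north-east run. I take it that there the solid supplies the partner, and the free catalyst uses the partner to turn left-handed substrate into left-handed product. The north-east charge of 0.12 mM equals 30.0% of the two substrates charged together, and the left-handed product of that run reads level from the first reading, with a mean reading of 14.9%. Dividing the product by the charge:

η = 14.9% / 30.0% = 0.495

I call η the partner yield: points of left-handed product won per point of solid reagent charged.

the same everywhere: left-handed substrate 2.0 × 10⁻⁴ M; right-handed substrate 2.0 × 10⁻⁴ M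
- north-east: solid reagent 0.12 mM; free catalyst 2 µM; run made earlier
- north-west: solid reagent 0.48 mM; free catalyst 2 µM; run made earlier
- flask: solid reagent 0.240 mM; free catalyst 2.0 µM; time 6.0 min

- north-east (time / min: left-handed substrate / %, left-handed product / %): 1.00: 35.9, 14.5; 2.00: 35.2, 14.7; 3.00: 34.6, 14.7; 4.00: 35.2, 15.6; 5.00: 34.7, 14.8
- north-west (time / min: left-handed substrate / %, left-handed product / %): 1.00: 36.7, 13.7; 2.00: 26.3, 24.6; 3.00: 21.1, 29.3; 4.00: 18.2, 32.5; 5.00: 17.2, 32.6

(each reading ± 0.5 percentage points)

1. at 6.0 min, what has stopped the reaction, if anything has (for what has run out or reacted, a solid counts together with what of it has only dissolved) (the partner has run out first / it is still moving / all of the left-handed substrate has reacted / no working catalyst is left / forward and back rates have come level)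
2. part of the left-handed substrate and right-handed substrate together gone at 6.0 min
3. the left-handed product standing at 6.0 min, as a percentage of the left-handed substrate and right-handed substrate together charged
4. the right-handed substrate standing at 6.0 min, as a percentage of the left-handed substrate and right-handed substrate together charged

- free catalyst is single-handed; left-handed substrate and right-handed substrate are mirror images of each other, charged as a racemate, each of them at the stated concentration
- as a solid, counted per litre of solution: solid reagent
- the numbers in the tables scatter by 0.5 percentage points (one standard deviation)
- at the start none of the solid reagent is in solution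
- the reaction counts as stopped when no species that holds the left-handed substrate and right-handed substrate together changes by six tenths of a point or more over the second half of the time

To whoever takes over the bench: the flask holds the racemate, free catalyst and 0.240 mM of solid reagent, which is 60.0% on the same count. I treat the partner as the limiting reagent and expect

left-handed product = η × 60.0% = 29.7%

The north-west run, with more solid reagent, read 29.3% of left-handed product at 3.00 min, earlier than the 6.0 min of this flask, so I expect this flask to be standing still when you come. At its last reading the north-west run has an η of 0.272, lower than the north-east value, so I take my figure as the top of a range. Please add no solid reagent, since that changes the count under test.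

The forecast agrees with my figure: the partner has run out first, 30% gone, 29.7% left-handed product, 50% right-handed substrate. Its ground is that “each product seems to use about 2 partner”.

    free catalyst + left-handed substrate ⇌ catalyst intermediate A (K = 21400 L mol⁻¹, k = 2.07 × 10⁶ L mol⁻¹ s⁻¹)
    free catalyst + right-handed substrate ⇌ catalyst intermediate B (K = 1900 L mol⁻¹, k = 2.75 × 10⁶ L mol⁻¹ s⁻¹)
    partner + catalyst intermediate A → free catalyst + left-handed product (k = 1.06 × 10⁵ L mol⁻¹ s⁻¹)
    partner + catalyst intermediate B → free catalyst + right-handed product (k = 2500 L mol⁻¹ s⁻¹)
    partner + free catalyst → spent catalyst (k = 4160 L mol⁻¹ s⁻¹)
    partner → decomposed reagent (k = 0.128 s⁻¹)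
    solid reagent ⇌ partner, rate k7*(cs7 - [partner]) while solid is left; crystals form when [partner] > cs7 (solubility = 0.0210 mM, k = 0.147 s⁻¹)

At 6.0 min the outcome in the flask is that the partner has run out first, with 25.4% gone, 25.2% left-handed product and 49.9% right-handed substrate, so its η is 0.420, lower than the north-east value. While solid reagent lasted, with 68.8% of it at 0.600 min, the partner went to left-handed product, to decomposed reagent, whose net turnover up to 6.0 min is 34.4% of the substrates charged, and to spent catalyst, which holds 65.2% of the catalyst charged at 6.00 min. At 3.00 min the solid reagent stood at 0% and the partner at 8.41 × 10⁻¹⁰ M, and the flask stayed level afterwards. The neighbour flask with 1.2 × 10⁻⁶ M of free catalyst, on the same solid reagent, gives 18.0% left-handed product, an η of 0.300.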